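## The problem

The target is the bis-imide of an α-truxillic-type diacid with two molecules of 5,6-dihydropyridin-2(1H)-one. Its core is a cyclobutane with acyl groups on C1 and C3 and 3,4-dimethoxyphenyl groups on C2 and C4 (head-to-tail pattern). All four ring carbons are stereocentres. The aryl groups are trans to each other across the ring and so are the acyl groups, so each acyl group is cis to one neighbouring aryl group and trans to the other. The molecule has a centre of inversion and is achiral, so only relative configuration has to be controlled.

The aryl-bearing carbons C2 and C4 are configurationally inert once made and can act as control elements. C1 and C3 are enolisable. These two centres must therefore be kept away from prolonged base or Lewis acid. The N-acyl lactams are acyl-transfer-active imides and Michael acceptors, and the veratryl rings are easily halogenated or oxidised, so the heterocycles must go on last and under mild conditions.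

The feature that opens a new route is this: each exocyclic carbonyl carbon sits on a ring carbon (C1 or C3) that lies between both aryl-bearing carbons. If the carbonyl carbon on C1 is re-inserted into the C1–C4 bond and that on C3 into the C3–C2 bond (opposite edges of the ring), a 3,6-diarylcyclohexane results that is oxygenated on its other four carbons. In the forward sense both carbons can be pushed out of a six-membered ring by two 1,2-shifts.

## Retrosynthesis

**Imide bonds.** The two N–C(=O) bonds of target 15 are cut first, giving diacid chloride 12 and lactam 13, which reacts as its lithium amide 14. Cutting here, and not earlier, keeps the base- and nucleophile-sensitive imides out of every other step. The precursor loses both heterocycles and becomes a C2/C4-diaryl cyclobutane diacid derivative. The forward reaction must acylate nitrogen twice without enolising the acyl-bearing ring carbons.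

**Oxidation level.** Acid chloride 12 is traced through diacid 11 to dialdehyde 10. No skeletal bond is cut; the aldehyde level is chosen because a ring contraction of an epoxide delivers a formyl group. The forward reactions must oxidise and activate without touching the centres alpha to the carbonyl groups.

**Ring contraction (key disconnection).** In 10 the ring bonds C1–C4 and C2–C3 are cut and each formyl carbon is reconnected to the aryl-bearing carbon just released. This gives anti bis-epoxide 7 of a trans-3,6-diarylcyclohexa-1,4-diene. The neighbouring option, cutting two parallel ring bonds to two cinnamoyl halves, leaves head-to-tail regiochemistry and all four stereocentres to crystal packing. Here the regiochemistry is built into the six-membered ring and the stereochemistry follows from two stereospecific shifts. Precursor 7 is centrosymmetric and has only two stereochemical elements (trans aryl groups, anti oxiranes). The forward step passes through bis(bromohydrin) 8 and bromohydrin aldehyde 9; it requires carbon migration to beat hydride shift twice, the second time from a five- to a four-membered ring.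

**Epoxides.** The four C–O bonds of 7 are removed to give trans-diene 5, by way of mono-epoxide 6. The forward reaction must place the second oxirane anti to the first.

**Dearomatisation.** The two C–H bonds at the aryl-bearing carbons of 5 are removed to give terphenyl 3, by way of cyclohexadienyl anion 4. This turns a stereodefined ring into a flat aromatic compound. The price is that the forward protonation must deliver the trans isomer, which it cannot be forced to do.

**Biaryl bonds.** The two aryl–aryl bonds of 3 are cut to give diboronic acid 1 and aryl bromide 2, both commercial. The forward reaction is a two-fold cross-coupling with no selectivity demand.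

## Roads not taken

**Alternative 1:** The cut removes both aryl–cyclobutane bonds and derives the ring from a 2-pyranone. Irradiation of methyl coumalate A1 effects a 4π electrocyclisation to the bicyclic lactone A2. Reduction to a cis-1,3-cyclobutane diacid derivative, attachment of a bidentate directing amide, two palladium-catalysed C–H arylations, epimerisation and amide exchange would follow.
- Merits: every operation is of a known type, the aryl groups come from simple aryl halides, and unsymmetrical analogues are accessible. In precedent, and in having no stereorandom step, this road is better than the chosen one.
- Weak points for this target: the two aryl groups are identical and the molecule is centrosymmetric, which a one-aryl-at-a-time sequence cannot exploit. A directing group must be put on and taken off, the cis-1,3-diacyl pattern from A2 must be epimerised to trans, and A2 is a labile photoproduct. The sequence is clearly longer.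
- What the chosen plan sets against it: seven steps, symmetry used in every step, and both acyl-bearing centres set in one operation from the geometry of 7 without an auxiliary.

**Alternative 2:** The cut goes through both arenes, which are built last on a preformed cyclobutane. The diyne A3 and two molecules of 2,3-dimethoxybuta-1,3-diene A4 would undergo a double cobalt-catalysed [4+2] cycloaddition to the bis(cyclohexadiene) A5, followed by dehydrogenation to the arenes.
- Merits: convergent, neutral conditions that spare the ester-bearing centres, and late variation of the arenes. Its key step is a known reaction type, which step 4 of the chosen plan is not.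
- Weak points: A3 already contains all four stereocentres in the α pattern. It would itself have to come from a head-to-tail dimerisation of an enyne ester, so the central problem is only moved to a less tractable substrate. A4 and the enol ethers of A5 are acid-labile, and an extra oxidation is needed.
- Comparison: the chosen plan makes ring and stereocentres together from a flat aromatic precursor, whereas this road does not address how the ring is made.

**Alternative 3:** The cut is the [2+2] retron, with each acyl group tied to its own aryl group as a lactone. Irradiation of scoparone A6 would give the anti head-to-tail dimer A7. Opening of both lactones, removal of the two phenolic oxygens and imide formation would follow.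
- Merits: the ring and all four stereocentres arise in one step of a known type from a commercial coumarin. The lactone tether enforces exactly the two cis acyl/aryl relations of the target, and A7 maps directly onto the required configuration. In precedent and in stereocentres set per step, this road is better than the chosen plan.
- Weak points: coumarin photodimerisation generally prefers head-to-head dimers, so the anti head-to-tail isomer is likely to be a minor component unless a template is found. The target has no oxygen ortho to the ring on its arenes, so two aryl C–O bonds must be reduced away after ring opening, with the enolisable centres exposed to base on the way.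
- What the chosen plan sets against it: no head-to-head/head-to-tail question, no superfluous oxygen, and three routine steps after the key step. Its own debts are an unprecedented five-to-four contraction and a protonation without facial control in step 2.

Key step: step 4

Remark: the target and compounds 5, 7, 8, 10, 11 and 12 are achiral (centrosymmetric); stereodescriptors in the SMILES strings give relative configuration, and the chiral intermediates 6 and 9 are racemates.

Remark: where a step repeats one reaction at the two equivalent ends of a symmetric compound, the half-converted species is numbered only if the second event has its own selectivity question (6) or changes the ring size (9).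

## Route

Step 1
Reactants: 1 benzene-1,4-diyldiboronic acid; 2 4-bromo-1,2-dimethoxybenzene (2.2 equiv)
Product: 3 3,3'',4,4''-tetramethoxy-1,1':4',1''-terphenyl
Conditions: Pd(PPh3)4 (cat.), K2CO3, PhMe–EtOH–H2O, 85 °C
Reagents that add atoms: none
Why: Two-fold Suzuki–Miyaura coupling under zerovalent palladium catalysis; the electron-rich aryl bromide and the unhindered para-diboronic acid are standard partners and the sparingly soluble terphenyl should crystallise from the mixture. No stereocentre is formed.

Step 2
Reactants: 3 3,3'',4,4''-tetramethoxy-1,1':4',1''-terphenyl
Product: 5 trans-3,6-bis(3,4-dimethoxyphenyl)cyclohexa-1,4-diene, via lithium 1,4-diarylcyclohexadienide 4 (not isolated)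
Conditions: Li (2.2 equiv), NH3(l)–THF, −78 °C; then NH4Cl
Reagents that add atoms: none
Why: Birch-type metal–ammonia reduction: the terphenyl takes up two electrons far more readily than an isolated veratrole ring, charge collects at the two aryl-bearing carbons of the central ring (the para-methoxy groups disfavour charge in the outer rings), ammonia protonates one of them to give the benzylic pentadienyl anion 4, and ammonium chloride protonates 4 kinetically at its central carbon to give the unconjugated 1,4-diene. The remote ring stereocentre exerts no facial control on this second protonation, so cis and trans isomers should both form; the centrosymmetric trans isomer 5, which alone leads to the target, is to be separated by crystallisation.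

Step 3
Reactants: 5 trans-3,6-bis(3,4-dimethoxyphenyl)cyclohexa-1,4-diene
Product: 7 2,6-bis(3,4-dimethoxyphenyl)-4,8-dioxatricyclo[5.1.0.0(3,5)]octane (oxiranes anti; aryl groups trans), via racemic mono-epoxide 6 (not isolated)
Conditions: mCPBA (2.4 equiv), NaHCO3, CH2Cl2, 0 °C to rt
Reagents that add atoms: m-chloroperoxybenzoic acid, O=C(OO)c1cccc(Cl)c1
Why: Prilezhaev epoxidation with buffered peracid: the two faces of each double bond of 5 are equivalent by the twofold axis through the double-bond midpoints, so 6 is a single racemate, and the second oxygen should enter anti to the first oxirane (dipole and steric repulsion, as is usual for cyclohexa-1,4-dienes) to give centrosymmetric 7. The minor syn isomer is to be removed by chromatography or crystallisation.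

Step 4
Reactants: 7 2,6-bis(3,4-dimethoxyphenyl)-4,8-dioxatricyclo[5.1.0.0(3,5)]octane (anti bis-epoxide)
Product: 10 2,4-bis(3,4-dimethoxyphenyl)cyclobutane-1,3-dicarbaldehyde (formyl groups trans; aryl groups trans), via all-trans bis(bromohydrin) magnesium alkoxide 8 (not isolated), via bromohydrin cyclopentanecarbaldehyde 9 (not isolated)
Conditions: MgBr2·OEt2 (2.2 equiv), Et2O–PhMe, 0 °C; then PhMe, 60 °C
Reagents that add atoms: none
Why: Proposed new method: magnesium bromide should open both oxiranes by anti attack of bromide, preferentially at the carbon whose neighbouring aryl group is cis to the oxirane oxygen and so leaves the rear side free, giving the all-trans bis(bromohydrin) alkoxide 8, whose all-equatorial chair places each C–Br bond antiperiplanar to the ring bond between the adjacent carbinol carbon and its aryl-bearing neighbour. On warming, that aryl-bearing carbon migrates to the bromide-bearing carbon while the alkoxide carbon becomes the formyl group (semipinacol shift), contracting six to five (9), and the same event at the second bromohydrin contracts five to four (10). The closest known reaction type is the magnesium or lithium bromide mediated Meinwald-type contraction of cyclohexene oxides to cyclopentanecarbaldehydes through their trans-halohydrin salts; the first stage follows it directly, whereas a cyclopentane-to-cyclobutane contraction of this kind is without precedent and has to pay for the added ring strain. The cyclobutane is therefore closed in two stages, each an intramolecular 1,2-shift in which a ring C–C bond displaces bromide from the adjacent carbon with inversion (a three-centre, SN2-like closure), not by cyclisation of a chain. The two new stereocentres are the formyl-bearing carbons: each is fixed by double inversion relative to its oxirane (bromide anti, then the migrating carbon anti to bromide), so each formyl group ends on the face opposite its parent oxirane oxygen and cis to the aryl group of the carbon that migrated; anti oxiranes therefore give trans formyl groups, and the migrating benzylic carbons keep their configuration, so the aryl groups stay trans. The step needs carbon migration to beat hydride shift, elimination and aromatisation, and both contractions to take the same halohydrin pathway: the trans-halohydrin geometry holds the carbinol hydrogen syn to bromide and out of reach, the flanking aryl groups are gauche to the leaving group in the reactive conformer so that aryl participation is disfavoured, and the electron-rich aryl group on the migrating carbon stabilises the bridged transition state. Either regiochemistry of bromide opening leads to the same product, so no regiocontrol is needed; 10 is to be oxidised at once because its formyl-bearing centres are epimerisable.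

Step 5
Reactants: 10 2,4-bis(3,4-dimethoxyphenyl)cyclobutane-1,3-dicarbaldehyde
Product: 11 2,4-bis(3,4-dimethoxyphenyl)cyclobutane-1,3-dicarboxylic acid (α-truxillic configuration)
Conditions: NaClO2, NaH2PO4, 2-methylbut-2-ene, t-BuOH–H2O, 0 °C to rt
Reagents that add atoms: sodium chlorite, [Na+].[O-]Cl=O
Why: Pinnick (Lindgren) oxidation: chlorous acid adds to each formyl group and fragments without enolisation, so both epimerisable centres should keep their configuration. The alkene scavenger removes hypochlorous acid before it can chlorinate the veratryl rings.

Step 6
Reactants: 11 2,4-bis(3,4-dimethoxyphenyl)cyclobutane-1,3-dicarboxylic acid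
Product: 12 2,4-bis(3,4-dimethoxyphenyl)cyclobutane-1,3-dicarbonyl dichloride
Conditions: (COCl)2, DMF (cat.), CH2Cl2, 0 °C to rt
Reagents that add atoms: oxalyl chloride, O=C(Cl)C(=O)Cl
Why: Acid chloride formation through the Vilsmeier-type chloroiminium species from catalytic DMF; the conditions are base-free, so the centres alpha to the carbonyl groups are not expected to move, and the volatile by-products allow direct use of crude 12.

Step 7
Reactants: 12 2,4-bis(3,4-dimethoxyphenyl)cyclobutane-1,3-dicarbonyl dichloride; 13 5,6-dihydropyridin-2(1H)-one (2.2 equiv)
Product: 15 1,1'-[2,4-bis(3,4-dimethoxyphenyl)cyclobutane-1,3-diyldicarbonyl]bis(5,6-dihydropyridin-2(1H)-one) (target), via N-lithio lactam 14 (not isolated)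
Conditions: LiN(SiMe3)2, THF, −78 °C; then 12, −78 to 0 °C
Reagents that add atoms: none
Why: N-Acylation of a lithium lactamide by an acid chloride, the standard entry to N-acyl-5,6-dihydropyridin-2(1H)-one imides: 13 is deprotonated completely before 12 is added cold, so the weakly basic amide anion 14 attacks the acyl carbon faster than it can form a ketene from 12. No stereocentre is formed and the four ring centres are carried through unchanged.

## Compound list

1 | benzene-1,4-diyldiboronic acid | OB(O)c1ccc(B(O)O)cc1 | starting material
2 | 4-bromo-1,2-dimethoxybenzene | COc1ccc(Br)cc1OC | starting material
3 | 3,3'',4,4''-tetramethoxy-1,1':4',1''-terphenyl | COc1ccc(-c2ccc(-c3ccc(OC)c(OC)c3)cc2)cc1OC | intermediate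
4 | lithium 1,4-bis(3,4-dimethoxyphenyl)cyclohexa-2,5-dien-1-ide | [Li+].COc1ccc(cc1OC)[C-]1C=CC(C=C1)c1ccc(OC)c(OC)c1 | intermediate (not isolated)
5 | trans-3,6-bis(3,4-dimethoxyphenyl)cyclohexa-1,4-diene | COc1ccc([C@H]2C=C[C@H](c3ccc(OC)c(OC)c3)C=C2)cc1OC | intermediate
6 | racemic 2,5-bis(3,4-dimethoxyphenyl)-7-oxabicyclo[4.1.0]hept-3-ene, aryl groups trans | COc1ccc([C@H]2[C@@H]3O[C@@H]3[C@H](c3ccc(OC)c(OC)c3)C=C2)cc1OC | intermediate (not isolated)
7 | 2,6-bis(3,4-dimethoxyphenyl)-4,8-dioxatricyclo[5.1.0.0(3,5)]octane, oxiranes anti, aryl groups trans | COc1ccc([C@H]2[C@@H]3O[C@@H]3[C@H](c3ccc(OC)c(OC)c3)[C@H]3O[C@@H]23)cc1OC | intermediate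
8 | all-trans 2,5-dibromo-3,6-bis(3,4-dimethoxyphenyl)cyclohexane-1,4-diol, present as its bis(bromomagnesium) alkoxide (drawn as the diol) | COc1ccc([C@H]2[C@H](O)[C@@H](Br)[C@H](c3ccc(OC)c(OC)c3)[C@@H](O)[C@@H]2Br)cc1OC | intermediate (not isolated)
9 | racemic 4-bromo-2,5-bis(3,4-dimethoxyphenyl)-3-hydroxycyclopentane-1-carbaldehyde, present as its bromomagnesium alkoxide (drawn as the alcohol); formyl cis to the C5 aryl group, all other vicinal pairs trans | COc1ccc([C@H]2[C@@H](C=O)[C@H](c3ccc(OC)c(OC)c3)[C@@H](O)[C@@H]2Br)cc1OC | intermediate (not isolated)
10 | 2,4-bis(3,4-dimethoxyphenyl)cyclobutane-1,3-dicarbaldehyde, formyl groups trans, aryl groups trans | COc1ccc([C@H]2[C@H](C=O)[C@H](c3ccc(OC)c(OC)c3)[C@H]2C=O)cc1OC | intermediate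
11 | 2,4-bis(3,4-dimethoxyphenyl)cyclobutane-1,3-dicarboxylic acid, α-truxillic configuration | COc1ccc([C@H]2[C@H](C(=O)O)[C@H](c3ccc(OC)c(OC)c3)[C@H]2C(=O)O)cc1OC | intermediate
12 | 2,4-bis(3,4-dimethoxyphenyl)cyclobutane-1,3-dicarbonyl dichloride | COc1ccc([C@H]2[C@H](C(=O)Cl)[C@H](c3ccc(OC)c(OC)c3)[C@H]2C(=O)Cl)cc1OC | intermediate
13 | 5,6-dihydropyridin-2(1H)-one | O=C1C=CCCN1 | starting material
14 | 1-lithio-5,6-dihydropyridin-2(1H)-one | [Li]N1CCC=CC1=O | intermediate (not isolated)
15 | 1,1'-[2,4-bis(3,4-dimethoxyphenyl)cyclobutane-1,3-diyldicarbonyl]bis(5,6-dihydropyridin-2(1H)-one), CNP0199212.1 | COc1ccc([C@H]2[C@H](C(=O)N3CCC=CC3=O)[C@H](c3ccc(OC)c(OC)c3)[C@H]2C(=O)N2CCC=CC2=O)cc1OC | target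

## Step count and risk

Total: 7 steps. Longest linear sequence: 7 steps (1 and 2 to 15).

**Step 4 (key step, proposed new method).**
- What may go wrong: the second shift fails to compete. The bromohydrin alkoxide of 9 may instead reclose to the oxirane, exchange bromide and collapse by hydride shift to a cyclopentanone, or eliminate, because the five-to-four contraction must pay about the full strain of a cyclobutane. In the first stage, aryl participation or hydride shift from a benzylic carbon could lead to aromatisation. The warm Lewis acidic medium may also epimerise the formyl-bearing centres.
- Fallback (known chemistry): set out from 2. A Mizoroki–Heck coupling with acrylic acid (Pd(OAc)2, P(o-tol)3, Et3N, DMF, 100 °C) gives (E)-3,4-dimethoxycinnamic acid F1. Provided F1 crystallises in the head-to-tail (α-type) packing, irradiation of the solid effects the topochemical [2+2] photodimerisation to the centrosymmetric head-to-tail dimer, which is diacid 11. The route is rejoined at 11 and steps 1 to 5 are bypassed.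

**Step 2.**
- What may go wrong: no facial selectivity in the protonation of 4 (the controlling centre is 1,4-remote on a nearly flat ring), so at best about half of the material has the trans configuration. Amide-induced migration of the double bonds into conjugation with re-aromatisation, or reductive loss of methoxy groups, may add to this.
- Fallback: set out from 3 and move the stereochemical sorting into the oxidation. The unseparated diene mixture is bis-epoxidised as in step 3. The cis-diene, cis-3,6-bis(3,4-dimethoxyphenyl)cyclohexa-1,4-diene F2, can only place both oxiranes on the face remote from its two cofacial aryl groups. It gives the strongly dipolar syn bis-epoxide F3, which should separate readily on silica from the centrosymmetric, weakly polar 7; the route is rejoined at 7. Any F2 isolated is returned to 3 by dehydrogenation with DDQ.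

**Step 3.**
- What may go wrong: insufficient anti selectivity in the second epoxidation. Each face of the remaining double bond of 6 carries one flanking aryl group, so only the remote oxirane differentiates them. Oxidative aromatisation of the doubly allylic, benzylic positions is a second risk.
- Fallback: set out from 5 with one equivalent of peracid and isolate 6. If the electrophile prefers the face syn to the oxirane, the halohydrin route inverts the outcome. NBS in aqueous DMSO at 0 °C forms the bromonium ion on that face and water opens it from the other, giving the bromohydrin 4-bromo-2,5-bis(3,4-dimethoxyphenyl)-7-oxabicyclo[4.1.0]heptan-3-ol F4 (hydroxyl anti to the oxirane). K2CO3 in MeOH closes it to 7, where the route is rejoined. Either regiochemistry of water attack closes to the same oxirane. Competing ring bromination of the veratryl groups is the limit of this variant.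

**Step 7.**
- What may go wrong: base-induced epimerisation of the acyl-bearing centres through ketene formation from 12, incomplete second acylation at a carbonyl flanked by a cis aryl group, or conjugate addition of 14 to the enone of product or lactam.
- Fallback: replace the metal amide by neutral silyl-transfer acylation. Set out from 13: Me3SiCl and Et3N give 1-(trimethylsilyl)-5,6-dihydropyridin-2(1H)-one F5, which is heated with 12 in toluene. It acylates at nitrogen with loss of chlorotrimethylsilane and gives 15 directly, with no strong base present.

## Further compounds

F1 | step 4 | (E)-3,4-dimethoxycinnamic acid | COc1ccc(/C=C/C(=O)O)cc1OC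
F2 | step 2 | cis-3,6-bis(3,4-dimethoxyphenyl)cyclohexa-1,4-diene | COc1ccc([C@H]2C=C[C@@H](c3ccc(OC)c(OC)c3)C=C2)cc1OC
F3 | step 2 | 2,6-bis(3,4-dimethoxyphenyl)-4,8-dioxatricyclo[5.1.0.0(3,5)]octane, aryl groups cis, both oxiranes syn to each other and anti to the aryl groups | COc1ccc([C@H]2[C@@H]3O[C@@H]3[C@@H](c3ccc(OC)c(OC)c3)[C@@H]3O[C@H]23)cc1OC
F4 | step 3 | racemic 4-bromo-2,5-bis(3,4-dimethoxyphenyl)-7-oxabicyclo[4.1.0]heptan-3-ol, hydroxyl anti to the oxirane, bromine trans to hydroxyl | COc1ccc([C@H]2[C@@H]3O[C@@H]3[C@H](c3ccc(OC)c(OC)c3)[C@@H](O)[C@@H]2Br)cc1OC
F5 | step 7 | 1-(trimethylsilyl)-5,6-dihydropyridin-2(1H)-one | C[Si](C)(C)N1CCC=CC1=O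
A1 | alternative 1 | methyl coumalate (methyl 2-oxo-2H-pyran-5-carboxylate) | COC(=O)C1=COC(=O)C=C1
A2 | alternative 1 | methyl 3-oxo-2-oxabicyclo[2.2.0]hex-5-ene-6-carboxylate, cis-fused, racemic | COC(=O)C1=C[C@@H]2C(=O)O[C@H]12
A3 | alternative 2 | dimethyl 2,4-diethynylcyclobutane-1,3-dicarboxylate, ester groups trans, ethynyl groups trans | C#C[C@H]1[C@H](C(=O)OC)[C@H](C#C)[C@H]1C(=O)OC
A4 | alternative 2 | 2,3-dimethoxybuta-1,3-diene | COC(=C)C(=C)OC
A5 | alternative 2 | dimethyl 2,4-bis(4,5-dimethoxycyclohexa-1,4-dien-1-yl)cyclobutane-1,3-dicarboxylate | COC1=C(OC)CC(=CC1)[C@H]1[C@H](C(=O)OC)[C@H](C2=CCC(OC)=C(OC)C2)[C@H]1C(=O)OC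
A6 | alternative 3 | scoparone (6,7-dimethoxycoumarin) | COc1cc2ccc(=O)oc2cc1OC
A7 | alternative 3 | anti head-to-tail scoparone dimer (cyclobutane bis-lactone) | COc1cc3c(cc1OC)[C@H]2[C@H](C(=O)Oc4cc(OC)c(OC)cc45)[C@H]5[C@H]2C(=O)O3
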